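## Retrosynthetic overview
1. Komaroviquinone is an icetexane, a 6-7-6 skeleton in which C9 has migrated from C10 to C20, with a C7 hemiketal bridged to C10 by an oxygen. The quinone comes last, by Fremy oxidation of the C11 phenol (the open C14 position is para to it).
2. The seven-membered ring B and the oxa-bridge form together in one step. A 20-triflate with a C7 ketone undergoes a biomimetic 1,2-aryl (Wagner–Meerwein) shift through a phenonium ion, C9 moving from C10 to C20. The resulting tertiary C10 cation is captured by the C7 carbonyl oxygen, and water converts the oxocarbenium ion into the hemiketal.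
3. The C7 ketone and C20 alcohol come from carnosol: reduce the lactone, then oxidize the benzylic alcohol. Carnosol (the rosemary diterpene lactone) supplies ring A, the gem-dimethyl group, the isopropyl group, the catechol oxygens and the C5 stereocentre. C10 and C7 are set in the rearrangement.

Assumptions:
- Carnosol is the commercially available chiral-pool material in the normal abietane series (5α-H, 10β-C20), which matches C5 of the target. This is a semisynthesis from a natural product rather than a de novo synthesis.
- The 12-OH of carnosol is methylated selectively over the peri-hindered, hydrogen-bonded 11-OH.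
- Simple reagents are given by name and SMILES in each step and are not numbered.

## Route

**Step 1**
Reactants: 1 (carnosol)
Product: 2 (12-O-methylcarnosol)
Conditions: MeI (1.05 equiv), K2CO3, acetone, rt
Reagents that add atoms: iodomethane, CI
Why: Williamson O-methylation takes the more accessible 12-OH, because the 11-OH is hydrogen-bonded to the lactone carbonyl and hindered by the peri C20 group. No stereocentre is touched.

**Step 2**
Reactants: 2
Product: 3 (11-O-benzyl-12-O-methylcarnosol)
Conditions: BnBr, Cs2CO3, TBAI (cat.), DMF, 60 °C
Reagents that add atoms: benzyl bromide, BrCc1ccccc1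
Why: Williamson benzylation protects the remaining phenol. This matters because a free 11-O⁻ would close onto the C20 leaving group in step 5 and form an 11,20-ether.

**Step 3**
Reactants: 3
Product: 4 (7,20-diol: 7-hydroxy and 20-hydroxymethyl)
Conditions: LiAlH4, THF, 0 °C to reflux
Reagents that add atoms: none
Why: hydride reduction opens the bridging lactone to the primary C20 alcohol and the benzylic C7 alcohol. The aryl ethers survive, and C5 and C10 are unchanged.

**Step 4**
Reactants: 4
Product: 5 (11-O-benzyl-12-O-methyl-20-hydroxy-7-oxo-abieta-8,11,13-triene)
Conditions: activated MnO2 (excess), CH2Cl2, rt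
Reagents that add atoms: none
Why: MnO2 oxidizes only the benzylic secondary alcohol and leaves the neopentyl primary alcohol alone. The C7 stereocentre is removed here and is reset by the bridging in step 5.

**Step 5**
Reactants: 5
Product: 6 (ring-expanded icetexane hemiketal, 11-OBn)
Conditions: Tf2O, 2,6-lutidine, CH2Cl2, −78 to 0 °C; then aq. NaHCO3
Reagents that add atoms: water (the added hemiketal oxygen), O
Why: the neopentyl primary triflate ionizes with participation of the electron-rich aryl ring (phenonium ion). This is a Wagner–Meerwein 1,2-aryl shift, C9 moving from C10 to C20, which expands ring B from six to seven members. The tertiary C10 cation is trapped by the C7 carbonyl oxygen on the face syn to C6, which sets C10 with O axial, C20 equatorial and O cis to C6. The bridged bicycle then fixes C7, and water adds to the oxocarbenium ion to give the hemiketal. C5 keeps its configuration.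

**Step 6**
Reactants: 6
Product: 7 (11-hydroxy-12-methoxy hemiketal phenol)
Conditions: H2 (1 atm), 10% Pd/C, EtOAc, rt, short reaction time
Reagents that add atoms: none
Why: hydrogenolysis of the aryl benzyl ether. The hemiketal and the stereocentres are not affected.

**Step 7**
Reactants: 7
Product: 8 (komaroviquinone)
Conditions: Fremy's salt, acetone / aq. KH2PO4 (pH about 6), rt
Reagents that add atoms: water (source of the C14 carbonyl oxygen), O; Fremy's salt is only the oxidant, [K+].[K+].[O]N(S(=O)(=O)[O-])S(=O)(=O)[O-]
Why: the Teuber oxidation converts a phenol with a free para position into the p-quinone, giving the 11,14-dione with 12-OMe and 13-iPr retained. The buffer protects the acid-sensitive hemiketal.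

**Checks made**
- Ring sizes: ring A is a cyclohexane, ring B is seven-membered, and the THF bridge is C10–O–C7.
- The C12-OMe/C13-iPr quinone pattern and the formula C21H28O5 match the target.
- C5 comes from carnosol unchanged.
- C10 and C7 arise in step 5, and the C10 and C7 configurations in 8 match the given SMILES.
- Each step's products follow from its reactants with all atoms accounted for. In step 5, 5 and 6 are isomers.

## Compound list
1 | carnosol (20,7-lactone of 7-hydroxycarnosic acid, normal series) | CC(C)c1cc2c(c(O)c1O)[C@@]13CCCC(C)(C)[C@@H]1C[C@@H]2OC3=O | starting material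
2 | 12-O-methylcarnosol | CC(C)c1cc2c(c(O)c1OC)[C@@]13CCCC(C)(C)[C@@H]1C[C@@H]2OC3=O | intermediate
3 | 11-O-benzyl-12-O-methylcarnosol | CC(C)c1cc2c(c(OCc4ccccc4)c1OC)[C@@]13CCCC(C)(C)[C@@H]1C[C@@H]2OC3=O | intermediate
4 | 7,20-diol from lactone reduction | CC(C)c1cc2c(c(OCc4ccccc4)c1OC)[C@@]3(CO)CCCC(C)(C)[C@@H]3C[C@@H]2O | intermediate
5 | 20-hydroxy-7-oxo compound | CC(C)c1cc2c(c(OCc4ccccc4)c1OC)[C@@]3(CO)CCCC(C)(C)[C@@H]3CC2=O | intermediate
6 | ring-expanded icetexane hemiketal, 11-OBn, 12-OMe | CC(C)c1cc2c(c(OCc4ccccc4)c1OC)C[C@@]35CCCC(C)(C)[C@@H]3C[C@]2(O)O5 | intermediate
7 | 11-hydroxy-12-methoxy hemiketal phenol | CC(C)c1cc2c(c(O)c1OC)C[C@@]35CCCC(C)(C)[C@@H]3C[C@]2(O)O5 | intermediate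
8 | komaroviquinone | COC1=C(C(C)C)C(=O)C2=C(C[C@@]34CCCC(C)(C)[C@@H]3C[C@]2(O)O4)C1=O | target

**Total steps: 7. Longest linear sequence: 7 (from carnosol).**

## Three steps most likely to fail
1. **Step 5 (phenonium ring expansion and capture).** The ortho-acyl group deactivates the aryl ring. The cation may also eliminate, or the 11-OBn oxygen may trap it to give a dihydrobenzofuran.
   - Fallback: drop the ring expansion and build the skeleton de novo. Add 2-bromobenzyl-type ArCH2MgX to methyl 2-(2,2-dimethyl-6-oxocyclohexyl)acetate. The alkoxide lactonizes to the cis-fused γ-lactone. Br/Li exchange then adds the aryl lithium to the lactone carbonyl and closes ring B, giving the hemiketal directly.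
2. **Step 1 (12-OH over 11-OH selectivity).** Non-selective methylation would give the wrong regioisomer or the bis-ether.
   - Fallback: start from carnosic acid instead. The free acid directs 12-O-alkylation through the 11-OH···carboxylate hydrogen bond. Reduce the 20-acid with LiAlH4 and introduce C7 oxygen by DDQ benzylic oxidation, then continue from the 7-oxo-20-ol.
3. **Step 7 (Fremy oxidation in the presence of the hemiketal).** The hemiketal may ring-open, or the phenol may be over-oxidized.
   - Fallback: install the C14 oxygen earlier. Brominate C14 of 3 with NBS, convert to the 14-OH (Cu-catalysed hydroxylation), and carry the 11-OBn/14-OH arene through the sequence. After debenzylation, Ag2O oxidizes the 11,14-hydroquinone to the quinone.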